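**Plan**

1. Numbering and enabling feature: O1, C2 (heptyl), C3, C4 (ketone), C4a=C8a, C5, C6 (decyl), O7, C8 (lactone C=O); ring A is the dihydropyranone, ring B the lactone. In ring A, C2 is bound to O1 and C3 and C4 is a ketone, which is the pattern left when a C3=C4 enol ether captures an O1=C2 oxocarbenium ion. Saturating C4a=C8a creates two temporary stereocentres in ring B through which C6 can direct C2.
2. Retrosynthesis: add H2 across C4a=C8a; cut O1–C2 and C2–C3 (Prins) to octanal and a 3-hydroxy-4-(1-ethoxyvinyl) δ-lactone; then cut C8a–O (enolate hydroxylation), C4a–C4 (cuprate addition), the ring B alkene (metathesis), the ester C–O bond and the C5–allyl bond, back to 1,2-epoxydodecane.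
3. Forward: ring B closes first by ring-closing metathesis, ring A second by the Prins cyclisation, and the C4a=C8a alkene is restored last by dehydrogenation.
4. Stereochemistry: C6 comes from hydrolytic kinetic resolution of the epoxide; C4a is set trans to decyl by cuprate addition; the C8a oxygen is set anti to the C4a substituent by enolate hydroxylation; C2 follows from C8a through the chair Prins transition state; C4a and C8a are then erased.

Key step: step 7

Assumption: 1,2-epoxydodecane is bought as the racemate and resolved in step 1; compounds 3, 5, 8 and 15 are bought as such. Lactone positions 3 and 4 of compounds 7–16 become C8a and C4a of the bicycle.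

**Step 1**
Reactants: 1 rac-1,2-epoxydodecane
Product: 2 (S)-1,2-epoxydodecane
Conditions: (S,S)-Co(salen)(OAc) (0.5 mol%), H2O (0.55 equiv), THF, 0 °C to rt; distillation
Reagents that add atoms: none
Why: Jacobsen hydrolytic kinetic resolution, in which the (S,S)-configured trivalent cobalt complex of N,N′-bis(3,5-di-tert-butylsalicylidene)cyclohexane-1,2-diamine should hydrolyse the (R)-epoxide selectively, so that the (S)-epoxide carrying the future C6 centre is recovered.

**Step 2**
Reactants: 2 (S)-1,2-epoxydodecane; 3 vinylmagnesium bromide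
Product: 4 (4S)-tetradec-1-en-4-ol
Conditions: CH2=CHMgBr, CuI (10 mol%), THF, −30 to 0 °C; aq NH4Cl
Reagents that add atoms: none
Why: Copper-catalysed Grignard opening of a terminal epoxide takes place at the unsubstituted carbon, so the C–O stereocentre is untouched.

**Step 3**
Reactants: 4 (4S)-tetradec-1-en-4-ol; 5 acryloyl chloride
Product: 6 (4S)-tetradec-1-en-4-yl acrylate
Conditions: Et3N, CH2Cl2, 0 °C
Reagents that add atoms: none
Why: Acylation of a secondary alcohol with an acid chloride (esterification) installs the second alkene needed for ring closure.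

**Step 4**
Reactants: 6 (4S)-tetradec-1-en-4-yl acrylate
Product: 7 (6S)-6-decyl-5,6-dihydro-2H-pyran-2-one
Conditions: second-generation Grubbs catalyst, (H2IMes)(PCy3)Cl2Ru=CHPh (3 mol%), CH2Cl2 (0.01 M), 40 °C
Reagents that add atoms: none
Why: Ring-closing metathesis of the acrylate/allyl diene should give the six-membered unsaturated lactone (ring B) with loss of ethylene.

**Step 5**
Reactants: 7 (6S)-6-decyl-5,6-dihydro-2H-pyran-2-one; 8 ethyl vinyl ether
Product: 12 (4S,6S)-6-decyl-4-(1-ethoxyvinyl)tetrahydro-2H-pyran-2-one (4,6-trans), via 1-ethoxyvinyllithium 9 (not isolated), via lithium bis(1-ethoxyvinyl)cuprate 10 (not isolated), via lithium enolate 11 (not isolated)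
Conditions: 8, t-BuLi, THF, −78 to 0 °C; CuI, −78 to −40 °C; 7, −78 °C; aq NH4Cl/NH3 (pH 8)
Reagents that add atoms: none
Why: Conjugate addition of a Gilman α-alkoxyvinyl cuprate (an acyl anion equivalent) to the unsaturated δ-lactone should occur by axial attack on the half-chair anti to the pseudo-equatorial decyl group, which sets C4 (later C4a) trans to decyl as is usual for 6-substituted 5,6-dihydropyran-2-ones.

**Step 6**
Reactants: 12 (4S,6S)-6-decyl-4-(1-ethoxyvinyl)tetrahydro-2H-pyran-2-one
Product: 14 (3R,4S,6S)-6-decyl-4-(1-ethoxyvinyl)-3-hydroxytetrahydro-2H-pyran-2-one (3,4-trans, 3,6-cis), via potassium enolate 13 (not isolated)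
Conditions: KN(SiMe3)2, THF, −78 °C; 2-(phenylsulfonyl)-3-phenyloxaziridine, −78 °C; aq NH4Cl/NH3 (pH 8)
Reagents that add atoms: 2-(phenylsulfonyl)-3-phenyloxaziridine (Davis reagent), O=S(=O)(c1ccccc1)N1OC1c1ccccc1
Why: Davis enolate hydroxylation, in which the oxaziridine should approach the lactone enolate on the face opposite the adjacent ethoxyvinyl group, so that the new C3 oxygen (later on C8a) is trans to C4 and therefore cis to decyl.

**Step 7**
Reactants: 14 (3R,4S,6S)-6-decyl-4-(1-ethoxyvinyl)-3-hydroxytetrahydro-2H-pyran-2-one; 15 octanal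
Product: 19 (2R,4aS,6S,8aR)-6-decyl-2-heptylhexahydropyrano[2,3-c]pyran-4,8-dione (trans-fused), via silyl ether 16 (not isolated), via oxocarbenium triflate 17 (not isolated), via ethoxycarbenium triflate 18 (not isolated)
Conditions: Me3SiOTf (1.2 equiv), 2,6-di-tert-butyl-4-methylpyridine (1.5 equiv), CH2Cl2, −78 °C; then 15 (1.5 equiv), −78 to −40 °C; aq NaHCO3
Reagents that add atoms: none
Why: Me3SiOTf silylates the C8a hydroxyl (the pyridine takes up the triflic acid), the silyl ether condenses with octanal under Me3SiOTf catalysis to the (E)-oxocarbenium ion O1=C2 with loss of hexamethyldisiloxane, the enol ether terminus C3 attacks C2, and the ring-closed 4-ethoxycarbenium ion is discharged to the C4 ketone as EtOSiMe3. The closest known reaction is the Prins cyclisation of a homoallylic alcohol bearing an enol ether with an aldehyde (silyl enol ether Prins type), which gives 2,6-cis-tetrahydropyran-4-ones. Ring A closes in the 6-endo mode with respect to both the oxocarbenium and the enol ether π bonds. C2 is the only new stereocentre: the trans ring fusion is already fixed by the C4a and C8a configurations, so in the chair transition state heptyl takes the equatorial site and H2 ends up cis to H8a, which, with the C8a oxygen cis to decyl, is the (2R) configuration. The step needs condensation at oxygen to outrun protonation or intermolecular aldol-type attack on the enol ether, and equatorial over axial heptyl; the hindered pyridine keeps the medium free of protic acid, the tether makes capture intramolecular once the cation forms, and 2-oxonia-Cope scrambling is disfavoured because it would place positive charge at C8a next to the lactone carbonyl.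

**Step 8**
Reactants: 19 (2R,4aS,6S,8aR)-6-decyl-2-heptylhexahydropyrano[2,3-c]pyran-4,8-dione
Product: 20 (2R,6S,8aR)-6-decyl-2-heptyl-4-(trimethylsilyloxy)-2,3,5,6-tetrahydropyrano[2,3-c]pyran-8(8aH)-one (C4=C4a silyl enol ether)
Conditions: Me3SiCl, NaI, Et3N, MeCN, rt
Reagents that add atoms: chlorotrimethylsilane, C[Si](C)(C)Cl
Why: Thermodynamic silyl enol ether formation with Me3SiI made in the flask should favour the more substituted C4=C4a isomer over C3=C4 under these equilibrating conditions, and it leaves C2 untouched.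

**Step 9**
Reactants: 20 (2R,6S,8aR)-6-decyl-2-heptyl-4-(trimethylsilyloxy)-2,3,5,6-tetrahydropyrano[2,3-c]pyran-8(8aH)-one
Product: 21 (2R,6S)-6-decyl-2-heptyl-2,3,5,6-tetrahydropyrano[2,3-c]pyran-4,8-dione (target)
Conditions: Pd(OAc)2 (1.1 equiv), MeCN, rt
Reagents that add atoms: none
Why: Saegusa–Ito oxidation, in which the divalent palladium enolate at C4a should undergo syn β-hydride elimination with H8a to give the ring A endocyclic, push–pull conjugated C4a=C8a enone; no base is present, so C2 cannot epimerise by retro-oxa-Michael opening.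

**Compound list**

1 | rac-1,2-epoxydodecane (2-decyloxirane) | CCCCCCCCCCC1CO1 | starting material
2 | (S)-1,2-epoxydodecane | CCCCCCCCCC[C@H]1CO1 | intermediate
3 | vinylmagnesium bromide | C=C[Mg]Br | starting material
4 | (4S)-tetradec-1-en-4-ol | CCCCCCCCCC[C@H](O)CC=C | intermediate
5 | acryloyl chloride | C=CC(=O)Cl | starting material
6 | (4S)-tetradec-1-en-4-yl acrylate | CCCCCCCCCC[C@H](OC(=O)C=C)CC=C | intermediate
7 | (6S)-6-decyl-5,6-dihydro-2H-pyran-2-one | CCCCCCCCCC[C@H]1CC=CC(=O)O1 | intermediate
8 | ethyl vinyl ether | C=COCC | starting material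
9 | 1-ethoxyvinyllithium | [Li]C(=C)OCC | intermediate
10 | lithium bis(1-ethoxyvinyl)cuprate | [Li+].C=C(OCC)[Cu-]C(=C)OCC | intermediate
11 | lithium enolate of 12 | CCCCCCCCCC[C@H]1C[C@H](C(=C)OCC)C=C([O-])O1.[Li+] | intermediate
12 | (4S,6S)-6-decyl-4-(1-ethoxyvinyl)tetrahydro-2H-pyran-2-one | CCCCCCCCCC[C@H]1C[C@H](C(=C)OCC)CC(=O)O1 | intermediate
13 | potassium enolate of 12 | CCCCCCCCCC[C@H]1C[C@H](C(=C)OCC)C=C([O-])O1.[K+] | intermediate
14 | (3R,4S,6S)-6-decyl-4-(1-ethoxyvinyl)-3-hydroxytetrahydro-2H-pyran-2-one | CCCCCCCCCC[C@H]1C[C@H](C(=C)OCC)[C@@H](O)C(=O)O1 | intermediate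
15 | octanal | CCCCCCCC=O | starting material
16 | trimethylsilyl ether of 14 | CCCCCCCCCC[C@H]1C[C@H](C(=C)OCC)[C@@H](O[Si](C)(C)C)C(=O)O1 | intermediate
17 | (E)-oxocarbenium triflate from 16 and octanal | CCCCCCCCCC[C@H]1C[C@H](C(=C)OCC)[C@@H](/[O+]=C/CCCCCCC)C(=O)O1.[O-]S(=O)(=O)C(F)(F)F | intermediate
18 | ring-closed 4-ethoxycarbenium triflate | CCCCCCCCCC[C@H]1C[C@H]2[C@@H](O[C@H](CCCCCCC)CC2=[O+]CC)C(=O)O1.[O-]S(=O)(=O)C(F)(F)F | intermediate
19 | (2R,4aS,6S,8aR)-6-decyl-2-heptylhexahydropyrano[2,3-c]pyran-4,8-dione | CCCCCCCCCC[C@H]1C[C@H]2[C@@H](O[C@H](CCCCCCC)CC2=O)C(=O)O1 | intermediate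
20 | (2R,6S,8aR)-6-decyl-2-heptyl-4-(trimethylsilyloxy)-2,3,5,6-tetrahydropyrano[2,3-c]pyran-8(8aH)-one | CCCCCCCCCC[C@H]1CC2=C(O[Si](C)(C)C)C[C@@H](CCCCCCC)O[C@H]2C(=O)O1 | intermediate
21 | (2R,6S)-6-decyl-2-heptyl-2,3,5,6-tetrahydropyrano[2,3-c]pyran-4,8-dione | CCCCCCCCCC[C@H]1CC2=C(O[C@H](CCCCCCC)CC2=O)C(=O)O1 | target

**Step count and risks**

Total steps: 9. Longest linear sequence: 9 steps (1 to 21).

Steps most likely to fail:

Step 7. The acid-labile enol ether may be protonated, or may add to the activated aldehyde in an intermolecular aldol-type reaction, before the electron-poor C8a oxygen has condensed with octanal. The fallback replaces the enol ether by an allylsilane and sets out from 7. Copper-catalysed conjugate addition (CuI, Me3SiCl, THF, −78 °C) of [1-(trimethylsilylmethyl)vinyl]magnesium bromide F1, made from commercial (2-bromoallyl)trimethylsilane and magnesium, would give (4S,6S)-6-decyl-4-[3-(trimethylsilyl)prop-1-en-2-yl]tetrahydro-2H-pyran-2-one F2. Enolate hydroxylation as in step 6 would give (3R,4R,6S)-6-decyl-3-hydroxy-4-[3-(trimethylsilyl)prop-1-en-2-yl]tetrahydro-2H-pyran-2-one F3. Condensation with octanal 15 and Me3SiOTf (intramolecular silyl-modified Sakurai cyclisation, an allylsilane-terminated Prins closure through the same chair) would form the same O1–C2 and C2–C3 bonds and give (2R,4aR,6S,8aR)-6-decyl-2-heptyl-4-methylenehexahydropyrano[2,3-c]pyran-8-one F4. Ozonolysis (O3, CH2Cl2, −78 °C; Me2S) would return to the route at 19.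

Step 9. β-Hydride elimination from the palladium enolate may go toward C5 instead of C8a, giving the alkene on the wrong side of C4a. The fallback sets out from 20 and uses the acidity of H8a. N-Bromosuccinimide (THF, 0 °C) would brominate the enol ether at C4a to give (2R,6S,8aS)-4a-bromo-6-decyl-2-heptylhexahydropyrano[2,3-c]pyran-4,8-dione F5 (either C4a epimer). Brief treatment with Et3N (CH2Cl2, 0 °C) would then remove H8a, the only acidic β-hydrogen, and expel bromide by an E1cB elimination, arriving at 21.

Step 5. The α-alkoxyvinyl cuprate may decompose on warming or transfer its ligand too slowly, leading to 1,2-addition or recovered lactone. The fallback sets out from 7. Copper-catalysed addition of vinylmagnesium bromide 3 (CuI, Me3SiCl, THF, −78 °C) would give (4S,6S)-6-decyl-4-vinyltetrahydro-2H-pyran-2-one F6. Wacker oxidation (PdCl2, CuCl, O2, DMF/H2O, rt) would give (4S,6S)-4-acetyl-6-decyltetrahydro-2H-pyran-2-one F7, which must be kept away from base because C4 is now epimerisable. Ketalisation with EtOSiMe3 and catalytic Me3SiOTf (CH2Cl2, −78 °C) would give (4S,6S)-6-decyl-4-(1,1-diethoxyethyl)tetrahydro-2H-pyran-2-one F8. Loss of ethanol toward the methyl group with Me3SiOTf and i-Pr2NEt (CH2Cl2, −20 °C to rt) would return to the route at 12.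

**Further compounds**

F1 | step 7 | [1-(trimethylsilylmethyl)vinyl]magnesium bromide | C=C([Mg]Br)C[Si](C)(C)C
F2 | step 7 | (4S,6S)-6-decyl-4-[3-(trimethylsilyl)prop-1-en-2-yl]tetrahydro-2H-pyran-2-one | CCCCCCCCCC[C@H]1C[C@H](C(=C)C[Si](C)(C)C)CC(=O)O1
F3 | step 7 | (3R,4R,6S)-6-decyl-3-hydroxy-4-[3-(trimethylsilyl)prop-1-en-2-yl]tetrahydro-2H-pyran-2-one | CCCCCCCCCC[C@H]1C[C@H](C(=C)C[Si](C)(C)C)[C@@H](O)C(=O)O1
F4 | step 7 | (2R,4aR,6S,8aR)-6-decyl-2-heptyl-4-methylenehexahydropyrano[2,3-c]pyran-8-one | CCCCCCCCCC[C@H]1C[C@H]2[C@@H](O[C@H](CCCCCCC)CC2=C)C(=O)O1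
F5 | step 9 | (2R,6S,8aS)-4a-bromo-6-decyl-2-heptylhexahydropyrano[2,3-c]pyran-4,8-dione (either C4a epimer) | CCCCCCCCCC[C@H]1CC2(Br)[C@@H](O[C@H](CCCCCCC)CC2=O)C(=O)O1
F6 | step 5 | (4S,6S)-6-decyl-4-vinyltetrahydro-2H-pyran-2-one | CCCCCCCCCC[C@H]1C[C@H](C=C)CC(=O)O1
F7 | step 5 | (4S,6S)-4-acetyl-6-decyltetrahydro-2H-pyran-2-one | CCCCCCCCCC[C@H]1C[C@H](C(C)=O)CC(=O)O1
F8 | step 5 | (4S,6S)-6-decyl-4-(1,1-diethoxyethyl)tetrahydro-2H-pyran-2-one | CCCCCCCCCC[C@H]1C[C@H](C(C)(OCC)OCC)CC(=O)O1
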